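**Plan**
- Retrosynthesis: the lactone C1–O and C1–C8a bonds are cut first (CO inserted between an aryl bromide and the C3 hydroxyl), then the arene–C4 bond (aryl Grignard plus terminal epoxide), then C10'–C11' (methyl Grignard plus terminal epoxide), and last C1'–C2' and C7'–C8' (hexane-1,6-diyl di-Grignard plus two epichlorohydrins).
- Enabling feature: C3 (R) of the lactone ring and the side-chain carbinol C9' (S) lie at the two ends of the eight-methylene run C1'–C8' with the same spatial sense. The segment C4–C3–(C1'–C8')–C9'–C10' is therefore a hidden C2-symmetric 2,11-dioxygenated dodecane.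
- Forward: the C12 chain is made in one two-directional coupling, both ends become epoxides, one methyl opening desymmetrises the diepoxide, the arene is joined at the other end, and the lactone ring is closed last by carbonylation. One hydrogenolysis frees the three hydroxyls.
- Stereochemistry: both carbinol centres are carried over unchanged from (R)-epichlorohydrin; no later step breaks either C–O bond.

Key step: step 2

Assumption: the phenols and the side-chain carbinol are carried as benzyl ethers (arene from purchased 1-bromo-3,5-bis(benzyloxy)benzene), so the route ends with a neutral hydrogenolysis and no Lewis acid touches the secondary alcohol; (R)-epichlorohydrin is bought at 99% ee or better.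

**Step 1**
Reactants: 1 1,6-dibromohexane
Product: 2 hexane-1,6-diylbis(magnesium bromide), kept as a titrated THF solution
Conditions: Mg turnings (3 equiv), BrCH2CH2Br (cat.), THF, 25–40 °C, slow addition at high dilution
Reagents that add atoms: magnesium, [Mg]
Why: Grignard formation by insertion of magnesium into both primary C–Br bonds, with slow addition to excess activated metal to hold down Wurtz coupling.

**Step 2**
Reactants: 2 hexane-1,6-diylbis(magnesium bromide); 3 (R)-epichlorohydrin (2.2 equiv)
Product: 4 (2R,11R)-1,12-dichlorododecane-2,11-diol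
Conditions: CuI (10 mol%), THF, −40 → −20 °C, 2 added to 3; then cold 1 M HCl
Reagents that add atoms: none
Why: Each C–Mg end is transmetalated to copper and the resulting organocopper species opens the oxirane of 3 by SN2 at its unsubstituted CH2, which forms C3–C4 and C9–C10 of 4 (C1'–C2' and C7'–C8' of the target) and leaves magnesium chloro-alkoxides that are protonated on work-up. The closest known reaction is the CuI-catalysed opening of epichlorohydrin by a simple alkyl Grignard reagent to a 1-chloroalkan-2-ol, run here at both ends of one di-Grignard reagent. No ring is closed; two oxiranes are only opened. C2 and C11 are the carbinol carbons of two molecules of 3 whose C–O bonds are never broken, so both are reagent-controlled and R, and any (S)-3 is channelled mostly into the meso isomer, which raises the enantiomeric purity of the C2-symmetric isomer and may be depleted further by recrystallising 4. The step needs attack at the oxirane CH2 and not at C–Cl or the internal carbon, because substitution at C–Cl would deliver the opposite configuration. Copper catalysis at low temperature, addition of 2 into excess 3 and a cold acidic quench (before a chloro-alkoxide can close to an epoxide and be opened again) secure this.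

**Step 3**
Reactants: 4 (2R,11R)-1,12-dichlorododecane-2,11-diol
Product: 5 (2R,2'R)-2,2'-(octane-1,8-diyl)bis(oxirane)
Conditions: NaOH (powdered, 4 equiv), THF, rt
Reagents that add atoms: none
Why: Twofold intramolecular Williamson etherification (3-exo-tet) of the chloro-alkoxides, which leaves the C–O bonds at both stereocentres untouched so both stay R.

**Step 4**
Reactants: 5 (2R,2'R)-2,2'-(octane-1,8-diyl)bis(oxirane)
Product: 6 (3S)-11-[(2R)-oxiran-2-yl]undecan-3-ol
Conditions: MeMgBr (0.8 equiv), CuI (10 mol%), THF, −40 → −20 °C; sat. aq NH4Cl; unreacted 5 recovered and recycled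
Reagents that add atoms: methylmagnesium bromide, C[Mg]Br
Why: CuI-catalysed Grignard opening of a terminal epoxide at CH2 on a substrate whose two oxiranes are homotopic, so limiting MeMgBr should give one mono-adduct in a statistical mixture with recoverable 5 and the easily separated diol, and the untouched carbinol centre becomes S only because the new ethyl branch ranks below the long chain.

**Step 5**
Reactants: 6 (3S)-11-[(2R)-oxiran-2-yl]undecan-3-ol
Product: 7 (2R)-2-[(9S)-9-(benzyloxy)undecyl]oxirane
Conditions: NaH, BnBr, n-Bu4NI (cat.), THF, 0 °C → rt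
Reagents that add atoms: benzyl bromide, BrCc1ccccc1
Why: Williamson etherification of the sodium alkoxide with benzyl bromide, which a terminal epoxide tolerates at or below room temperature and which involves neither stereocentre.

**Step 6**
Reactants: 7 (2R)-2-[(9S)-9-(benzyloxy)undecyl]oxirane; 8 1-bromo-3,5-bis(benzyloxy)benzene (2 equiv)
Product: 10 (2R,11S)-11-(benzyloxy)-1-[3,5-bis(benzyloxy)phenyl]tridecan-2-ol, via arylmagnesium bromide 9 (not isolated)
Conditions: 8, Mg, THF, 50 °C; then CuI (15 mol%), 7, −30 → 0 °C; 1 M HCl
Reagents that add atoms: none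
Why: Grignard formation from 8 followed by CuI-catalysed SN2 opening of the terminal epoxide at CH2 forms the arene–C4 bond with the C3–O bond intact, so the future C3 stays R.

**Step 7**
Reactants: 10 (2R,11S)-11-(benzyloxy)-1-[3,5-bis(benzyloxy)phenyl]tridecan-2-ol
Product: 11 (2R,11S)-11-(benzyloxy)-1-[3,5-bis(benzyloxy)-2-bromophenyl]tridecan-2-ol
Conditions: NBS (1.0 equiv), MeCN, 0 °C, dark
Reagents that add atoms: N-bromosuccinimide, O=C1CCC(=O)N1Br
Why: Electrophilic aromatic bromination of the resorcinol diether ring, far more electron-rich than the benzyl rings, at one of its two equivalent positions ortho to the alkyl chain and para to a benzyloxy group, in preference to the hindered position between the two benzyloxy groups, with one equivalent of NBS limiting dibromination.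

**Step 8**
Reactants: 11 (2R,11S)-11-(benzyloxy)-1-[3,5-bis(benzyloxy)-2-bromophenyl]tridecan-2-ol
Product: 12 (3R)-6,8-bis(benzyloxy)-3-[(9S)-9-(benzyloxy)undecyl]isochroman-1-one
Conditions: CO (1 atm), Pd(OAc)2 (5 mol%), Xantphos (6 mol%), Et3N, toluene, 100 °C
Reagents that add atoms: carbon monoxide, [C-]#[O+]
Why: Palladium-catalysed carbonylative lactonisation, in which oxidative addition of the C–Br bond to zerovalent palladium, CO insertion and capture of the acylpalladium by the C3 hydroxyl close the six-membered lactone ring with the C3–O bond, and hence the R configuration, retained.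

**Step 9**
Reactants: 12 (3R)-6,8-bis(benzyloxy)-3-[(9S)-9-(benzyloxy)undecyl]isochroman-1-one
Product: 13 (3R)-6,8-dihydroxy-3-[(9S)-9-hydroxyundecyl]isochroman-1-one
Conditions: H2 (1 atm), 10% Pd/C, EtOAc–MeOH, rt
Reagents that add atoms: none
Why: Hydrogenolysis of the two aryl benzyl ethers and the secondary alkyl benzyl ether over palladium on carbon, under neutral conditions to which the lactone, the arene and the two non-benzylic stereocentres are inert.

**Compound list**
1 | 1,6-dibromohexane | BrCCCCCCBr | starting material
2 | hexane-1,6-diylbis(magnesium bromide) | Br[Mg]CCCCCC[Mg]Br | intermediate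
3 | (R)-epichlorohydrin, (2R)-2-(chloromethyl)oxirane | ClC[C@H]1CO1 | starting material
4 | (2R,11R)-1,12-dichlorododecane-2,11-diol | ClC[C@H](O)CCCCCCCC[C@@H](O)CCl | intermediate
5 | (2R,2'R)-2,2'-(octane-1,8-diyl)bis(oxirane) | C1O[C@@H]1CCCCCCCC[C@@H]1CO1 | intermediate
6 | (3S)-11-[(2R)-oxiran-2-yl]undecan-3-ol | CC[C@H](O)CCCCCCCC[C@@H]1CO1 | intermediate
7 | (2R)-2-[(9S)-9-(benzyloxy)undecyl]oxirane | CC[C@H](OCc1ccccc1)CCCCCCCC[C@@H]1CO1 | intermediate
8 | 1-bromo-3,5-bis(benzyloxy)benzene | Brc1cc(OCc2ccccc2)cc(OCc2ccccc2)c1 | starting material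
9 | [3,5-bis(benzyloxy)phenyl]magnesium bromide | Br[Mg]c1cc(OCc2ccccc2)cc(OCc2ccccc2)c1 | intermediate (not isolated)
10 | (2R,11S)-11-(benzyloxy)-1-[3,5-bis(benzyloxy)phenyl]tridecan-2-ol | CC[C@H](OCc1ccccc1)CCCCCCCC[C@@H](O)Cc1cc(OCc2ccccc2)cc(OCc2ccccc2)c1 | intermediate
11 | (2R,11S)-11-(benzyloxy)-1-[3,5-bis(benzyloxy)-2-bromophenyl]tridecan-2-ol | CC[C@H](OCc1ccccc1)CCCCCCCC[C@@H](O)Cc1cc(OCc2ccccc2)cc(OCc2ccccc2)c1Br | intermediate
12 | (3R)-6,8-bis(benzyloxy)-3-[(9S)-9-(benzyloxy)undecyl]isochroman-1-one | CC[C@H](OCc1ccccc1)CCCCCCCC[C@@H]1Cc2cc(OCc3ccccc3)cc(OCc3ccccc3)c2C(=O)O1 | intermediate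
13 | (3R)-6,8-dihydroxy-3-[(9S)-9-hydroxyundecyl]isochroman-1-one | CC[C@H](O)CCCCCCCC[C@@H]1Cc2cc(O)cc(O)c2C(=O)O1 | target

Total step count: 9. Longest linear sequence: 9 steps (1 → 13).

**Steps most likely to fail**

Step 2. Incomplete double metalation and Wurtz coupling in step 1 would leave chains with only one C–Mg end, and halide opening of the oxirane or premature closure of a chloro-alkoxide followed by a second Grignard attack would erode the twofold opening. The fallback sets out from 3 and returns at 5. Compound 3 is opened with commercial but-3-enylmagnesium bromide (CuI cat., THF, −40 °C) to (2R)-1-chlorohept-6-en-2-ol F1, and powdered NaOH closes this to (2R)-2-(pent-4-en-1-yl)oxirane F2. Self-metathesis of F2 with the second-generation Grubbs catalyst RuCl2(=CHPh)(PCy3)(H2IMes) in CH2Cl2 at 40 °C joins the two halves as (2R,2'R)-2,2'-(oct-4-ene-1,8-diyl)bis(oxirane) F3, whose alkene geometry is irrelevant. Diimide (2-nitrobenzenesulfonyl hydrazide, Et3N, CH2Cl2, rt) then saturates the alkene to give 5. The symmetry is still used, but the halves are made with a monofunctional Grignard reagent and joined by metathesis.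

Step 4. The opening is statistical, so over-reaction to the doubly methylated diol and unreacted 5 cap the throughput per pass, and halide opening of an oxirane to a bromohydrin would add to the loss. The fallback sets out from 3 and returns at 7, using the same chiral reagent twice in a one-directional sequence in which the chain ends differ from the start. 1-Bromo-6-chlorohexane and Mg in THF give 6-chlorohexylmagnesium bromide F4 by selective insertion into C–Br. CuI-catalysed opening of 3 gives (2R)-1,9-dichlorononan-2-ol F5, and NaOH closes it to (2R)-2-(7-chloroheptyl)oxirane F6. Excess MeMgBr with CuI opens F6 to (3S)-10-chlorodecan-3-ol F7, and NaH with BnBr gives {[(3S)-10-chlorodecan-3-yl]oxy}methylbenzene F8. Mg in refluxing THF converts the primary chloride into [(8S)-8-(benzyloxy)decyl]magnesium chloride F9. A second CuI-catalysed opening of 3 gives (2R,11S)-11-(benzyloxy)-1-chlorotridecan-2-ol F10, which NaOH closes to 7.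

Step 8. Oxidative addition of the electron-rich, doubly ortho-substituted C–Br bond may be slow under CO, so that catalyst deactivation and protodebromination compete with acyl formation. The fallback sets out from 11 and returns at 12. n-BuLi (2.2 equiv, THF, −78 °C) deprotonates the hydroxyl and exchanges bromine for lithium, and CO2 followed by acidic work-up gives 2,4-bis(benzyloxy)-6-[(2R,11S)-11-(benzyloxy)-2-hydroxytridecyl]benzoic acid F11. F11 should lactonise to 12 on warming with catalytic TsOH in toluene.

**Further compounds**
F1 | step 2 | (2R)-1-chlorohept-6-en-2-ol | ClC[C@H](O)CCCC=C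
F2 | step 2 | (2R)-2-(pent-4-en-1-yl)oxirane | C=CCCC[C@@H]1CO1
F3 | step 2 | (2R,2'R)-2,2'-(oct-4-ene-1,8-diyl)bis(oxirane) | C1O[C@@H]1CCCC=CCCC[C@@H]1CO1
F4 | step 4 | 6-chlorohexylmagnesium bromide | ClCCCCCC[Mg]Br
F5 | step 4 | (2R)-1,9-dichlorononan-2-ol | ClC[C@H](O)CCCCCCCCl
F6 | step 4 | (2R)-2-(7-chloroheptyl)oxirane | ClCCCCCCC[C@@H]1CO1
F7 | step 4 | (3S)-10-chlorodecan-3-ol | CC[C@H](O)CCCCCCCCl
F8 | step 4 | {[(3S)-10-chlorodecan-3-yl]oxy}methylbenzene | CC[C@H](OCc1ccccc1)CCCCCCCCl
F9 | step 4 | [(8S)-8-(benzyloxy)decyl]magnesium chloride | CC[C@H](OCc1ccccc1)CCCCCCC[Mg]Cl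
F10 | step 4 | (2R,11S)-11-(benzyloxy)-1-chlorotridecan-2-ol | CC[C@H](OCc1ccccc1)CCCCCCCC[C@@H](O)CCl
F11 | step 8 | 2,4-bis(benzyloxy)-6-[(2R,11S)-11-(benzyloxy)-2-hydroxytridecyl]benzoic acid | CC[C@H](OCc1ccccc1)CCCCCCCC[C@@H](O)Cc1cc(OCc2ccccc2)cc(OCc2ccccc2)c1C(=O)O
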